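## The problem

- The target is a (2S)-flavanone. A phloroglucinol-type ring A (C4a to C8a) is fused to the dihydropyranone ring C (O1, C2, C3, C4), and the catechol ring B sits on C2.
- Ring A carries three different oxygens: O1 in ring C, the hydrogen-bonded 5-OH and the 7-OMe. The C5 chain must sit on C8 and not on C6, although in any flavanone or chromone both carbons are activated by two oxygens to a similar degree.
- The chain is a (Z)-4-hydroxy-3-methylbut-2-enyl group, with C4''H2OH cis to C1''. Allylic oxidation of a prenyl group with SeO2 gives the other isomer, E and Z differ little in energy, and a [3,3] shift that creates C2''=C3'' must choose between CH3 and CH2O on C3'' without a steric handle.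
- C2 is the only stereocenter, so nothing in the molecule can control it. It is also labile: base opens ring C by retro-oxa-Michael reaction to the 2'-hydroxychalcone, helped by the 5-OH and, through a quinone methide, by the 4'-OH. It must therefore be set late and kept away from base.
- The catechol is sensitive to oxidation, and the allylic alcohol ionizes in acid.
- Two features of the structure open a short way in. First, in the ring-C-opened precursor 3 (2,6-dihydroxy-4-methoxyacetophenone), the carbons that become C6 and C8 are related by the mirror plane through C4a and C7, so a C–C bond formed there raises no C6/C8 question. Second, O4'' and C1'' are the ends of the unit C1''–C2''=C3''–C4''–O, which closes with a metal to a six-membered oxa-metallacycle only when C1'' and C4'' are cis, a chelate that exists only for the Z isomer.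

## Retrosynthesis

**14 from 13.** All four hydroxyl groups of target 14 are masked as silyl ethers in 13, so the last step is one buffered fluoride treatment. No acid touches the allylic alcohol, no base touches C2, and no hydrogenolysis touches the alkene.

**13 from 7 and 12.** The C2–C1' bond is cut, not the O1–C2 bond of the chalcone logic. The precursor is the flat, achiral chromone 7 and the arylboronic acid 12. The forward reaction is a rhodium-catalysed asymmetric 1,4-addition. It creates C2 in a C–C bond-forming step under nearly neutral conditions, as the last skeletal step, with the chiral diene ligand as the only controller. The chalcone cut would need an enantioselective oxa-Michael closure of an unactivated 2'-hydroxychalcone, for which precedent is weak.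

**7 from 5.** Ring C is opened at O1–C2 and C2–C3, and C2 comes from an amide acetal. The forward reaction is enaminone formation and cyclocondensation. It is required that only the phenol next to the chain (O2 of the acetophenone) is free. This is what places the chain on C8.

**5 from 4.** Two silyl groups are removed. Forward, a bulky silyl chloride must take the primary alcohol and the less hindered phenol O6 of triol 4, and leave O2, which is flanked by the acetyl group and the chain.

**4 from 2 and 3 (key disconnection).** The C8–C1'' bond is cut (C3–C1'' in acetophenone numbering), and with it the C2''=C3'' double bond and the free O4''–H are traced back to the vinyl cyclic carbonate 2.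

- Against the neighbouring cut C1''–C2'' (benzyl plus vinyl coupling): that cut needs both partners prefunctionalized.
- Against the cut C2''=C3'' (olefination): that cut needs an aldehyde and a later ester reduction next to a ketone.
- The chosen cut uses an aromatic C–H bond of the commercial, mirror-symmetric ketone 3 and a five-carbon reagent one step from a commercial epoxide.
- Asked of the forward reaction: C- and not O-allylation, attack at the CH2 terminus, one allylation only, and Z geometry from the oxa-palladacycle.

**2 from 1.** The carbonate is cut to isoprene monoxide 1 and CO2. The carbonate is preferred to the epoxide as allyl donor because it is not opened by the phenol without palladium.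

**12 from 9 from 8.** The boronic acid comes from 4-bromocatechol 8 by silylation to 9 and bromine–lithium exchange/borylation.

## Roads not taken

Alternative 1: The most obvious plan cuts O1–C2 and the C3–C2 bond (chalcone logic) and makes the chain by oxidation of a prenyl group.
- Forward: C-prenylation of 3 to A1, SeO2 oxidation to allylic alcohol A2, Claisen–Schmidt condensation with 3,4-dihydroxybenzaldehyde to chalcone A3, then oxa-Michael cyclization.
- Why the chosen plan is better: the [2,3] shift of the allylseleninic acid puts oxygen on the methyl group trans to the chain, so A2 is the E isomer, the wrong one, with no simple correction. A3 has two free ortho hydroxyl groups and closes to both the 6- and the 8-substituted flavanone. The closure is racemic and runs under conditions in which C2 is not configurationally stable.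
- The chosen plan fixes geometry, position and configuration by design in three separate, controlled events.

Alternative 2: Cut C8–C1'' by a para-Claisen–Cope relay from O5.
- Forward: the (2S)-5-O-allyl flavanone A4 is heated with Eu(fod)3; a [3,3] shift takes the chain from O5 to C6, and a Cope shift takes it on to C8.
- In its favour: the pericyclic relay settles the C6/C8 question and keeps ring A symmetric until late.
- Why the chosen plan is better: C2''=C3'' is destroyed in the first shift and re-made in the Cope shift. There CH3 and CH2OSi on the migrating quaternary carbon compete for the equatorial site of the chair without bias, so a mixture of geometrical isomers is expected. Heating a C2-stereogenic 5-hydroxyflavanone with a Lewis acid also endangers the stereocenter, and more steps follow once it is set.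

Alternative 3: Cut C2''=C3'' by a Z-selective olefination.
- Forward: O-allylation and Claisen rearrangement of 3 to the 3-allyl ketone A5, oxidative cleavage to arylacetaldehyde A6, Ando or Still–Gennari olefination to the (Z)-enoate A7, then reduction to the allylic alcohol.
- Why the chosen plan is better: A6 closes to a lactol with the ortho phenol. The ester of A7 cannot be reduced in the presence of the aryl ketone without protection or oxidation-state shuffling. The chain costs five or more steps, against one step in the chosen plan.

Key step: step 2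

Assumption: epoxide 1 and carbonate 2 are used as racemates, since their stereocenter is lost on ionization. The sense of induction of the diene ligand in step 7 is taken over from the cyclohexenone series, where the enone is presented to rhodium in the same way.

## Route

Step 1
Reactants: 1 2-methyl-2-vinyloxirane (isoprene monoxide, racemic)
Product: 2 4-methyl-4-vinyl-1,3-dioxolan-2-one (racemic)
Conditions: Pd(PPh3)4 (1 mol %), CO2 (1 atm), THF, 0 °C to rt; filtration through silica to remove palladium
Reagents that add atoms: carbon dioxide, O=C=O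
Why: Known palladium-catalysed CO2 insertion into vinyl epoxides: zerovalent palladium ionizes the allylic C–O bond, the alkoxide captures CO2, and the carbonate closes on the internal allyl terminus to the five-membered ring.

Step 2
Reactants: 2 4-methyl-4-vinyl-1,3-dioxolan-2-one; 3 1-(2,6-dihydroxy-4-methoxyphenyl)ethan-1-one
Product: 4 1-{2,6-dihydroxy-3-[(2Z)-4-hydroxy-3-methylbut-2-en-1-yl]-4-methoxyphenyl}ethan-1-one
Conditions: Pd2(dba)3·CHCl3 (2.5 mol %), DPEPhos (6 mol %), 3 (2 equiv), slow addition of 2, THF, 25 to 45 °C, argon line (CO2 vented)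
Reagents that add atoms: none
Why: Proposed new method: zerovalent palladium ionizes the tertiary allylic C–O bond of 2, CO2 leaves, and the alkoxide closes onto palladium to the six-membered oxa-palladacycle Pd–C1''H2–C2''H=C3''(CH3)–C4''H2–O, which can exist only with C1'' and C4'' cis. The alkoxide, a base of alcohol strength, takes the proton of the far more acidic phenol 3, and the chelated or hydrogen-bonded phenoxide attacks the unsubstituted allyl terminus C1'' through ring carbon C3; the cyclohexadienone formed tautomerizes to 4. The closest known reaction types are the palladium-catalysed decarboxylative allylic substitution of vinyl cyclic carbonates by amines, water, sulfinates and stabilized carbanions, which gives (Z)-allylic alcohols through this palladacycle, and the palladium-catalysed C-allylation of acylphloroglucinols by allylic carbonates; what is untested is their combination on a phenolic C–H nucleophile. No ring is closed and no stereocenter is formed; the element to be controlled is the C2''=C3'' geometry, and it is controlled by the Pd–O chelate (CH2O held anti on the allyl), supported after proton transfer by the OH···O(aryl) hydrogen bond, because syn/anti exchange at C3'' needs a palladium σ-bond to that tertiary carbon and is slow. Site selectivity needs no control, since C3 and C5 of 3 are homotopic. C- over O-allylation is secured by reversibility: allyl ethers of this acidic ortho-acylphenol re-ionize under zerovalent palladium, whereas the C–C bond does not. Excess 3 suppresses a second allylation, and a carbon nucleophile prefers the CH2 terminus over the quaternary one, so the linear product should result.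

Step 3
Reactants: 4 1-{2,6-dihydroxy-3-[(2Z)-4-hydroxy-3-methylbut-2-en-1-yl]-4-methoxyphenyl}ethan-1-one
Product: 5 1-{2-hydroxy-4-methoxy-3-[(2Z)-3-methyl-4-(triisopropylsilyloxy)but-2-en-1-yl]-6-(triisopropylsilyloxy)phenyl}ethan-1-one
Conditions: TIPSCl (2.3 equiv), imidazole (5 equiv), DMAP (cat.), DMF, 0 °C to rt
Reagents that add atoms: chlorotriisopropylsilane, CC(C)[Si](Cl)(C(C)C)C(C)C
Why: Silylation with a bulky silyl chloride: the primary alcohol reacts first, then the phenol flanked by hydrogen (O6) in preference to the phenol flanked by the chain (O2). Once O6 is silylated, the remaining 2-OH is locked in the hydrogen bond to the ketone and should stay free.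

Step 4
Reactants: 5 1-{2-hydroxy-4-methoxy-3-[(2Z)-3-methyl-4-(triisopropylsilyloxy)but-2-en-1-yl]-6-(triisopropylsilyloxy)phenyl}ethan-1-one
Product: 7 7-methoxy-8-[(2Z)-3-methyl-4-(triisopropylsilyloxy)but-2-en-1-yl]-5-(triisopropylsilyloxy)-4H-chromen-4-one, via enaminone 6 (not isolated)
Conditions: Me2NCH(OMe)2 (3 equiv), toluene, 90 °C; evaporation; then p-TsOH·H2O (1.2 equiv), CH2Cl2, 0 °C to rt
Reagents that add atoms: N,N-dimethylformamide dimethyl acetal, COC(OC)N(C)C
Why: Enaminone formation from the methyl ketone and the amide acetal, then acid-mediated addition–elimination cyclization (the standard chromone synthesis from 2-hydroxyacetophenones). Only O2 is free, so O1 ends up on the carbon next to the chain and the chain is at C8; the cold, short acid treatment should spare the trisubstituted alkene and the silyl ethers.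

Step 5
Reactants: 8 4-bromobenzene-1,2-diol
Product: 9 4-bromo-1,2-bis(tert-butyldimethylsilyloxy)benzene
Conditions: TBSCl (2.3 equiv), imidazole (5 equiv), DMF, rt
Reagents that add atoms: tert-butylchlorodimethylsilane, CC(C)(C)[Si](C)(C)Cl
Why: Standard silylation of both phenols; the silyl ethers match the fluoride-labile groups of ring A and the chain.

Step 6
Reactants: 9 4-bromo-1,2-bis(tert-butyldimethylsilyloxy)benzene
Product: 12 [3,4-bis(tert-butyldimethylsilyloxy)phenyl]boronic acid, via aryllithium 10 (not isolated), via lithium aryltriisopropoxyborate 11 (not isolated)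
Conditions: n-BuLi (1.05 equiv), THF, −78 °C; B(OiPr)3 (1.3 equiv), −78 °C to rt; 1 M HCl, 0 °C
Reagents that add atoms: triisopropyl borate, CC(C)OB(OC(C)C)OC(C)C; water, O
Why: Bromine–lithium exchange, borylation with a trialkyl borate and hydrolysis. The lithiated carbon is not ortho to a silyloxy group, so no 1,3-shift of silicon from oxygen to carbon can occur.

Step 7
Reactants: 7 7-methoxy-8-[(2Z)-3-methyl-4-(triisopropylsilyloxy)but-2-en-1-yl]-5-(triisopropylsilyloxy)-4H-chromen-4-one; 12 [3,4-bis(tert-butyldimethylsilyloxy)phenyl]boronic acid
Product: 13 (2S)-2-[3,4-bis(tert-butyldimethylsilyloxy)phenyl]-7-methoxy-8-[(2Z)-3-methyl-4-(triisopropylsilyloxy)but-2-en-1-yl]-5-(triisopropylsilyloxy)-2,3-dihydro-4H-chromen-4-one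
Conditions: [RhCl(C2H4)2]2 (2.5 mol %), (S,S)-Ph-bod* [(1S,4S)-2,5-diphenylbicyclo[2.2.2]octa-2,5-diene, 5.5 mol %], 12 (2.5 equiv), aq KOH (10 mol %), toluene/H2O, 40 °C
Reagents that add atoms: none
Why: Hayashi–Miyaura rhodium-catalysed asymmetric 1,4-addition of an arylboronic acid, a reaction type established for chromones with chiral diene ligands. The aryl–rhodium adds to C2 on the face chosen by the diene, and the (S,S)-ligand, antipode of the one that gives (R)-3-arylcyclohexanones (which map onto (R)-flavanones), should give 2S. The oxa-π-allyl rhodium is protonated by water, the hindered C4 ketone should resist a second addition, and the unactivated side-chain alkene is inert.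

Step 8
Reactants: 13 (2S)-2-[3,4-bis(tert-butyldimethylsilyloxy)phenyl]-7-methoxy-8-[(2Z)-3-methyl-4-(triisopropylsilyloxy)but-2-en-1-yl]-5-(triisopropylsilyloxy)-2,3-dihydro-4H-chromen-4-one
Product: 14 (2S)-2-(3,4-dihydroxyphenyl)-5-hydroxy-8-[(2Z)-4-hydroxy-3-methylbut-2-en-1-yl]-7-methoxy-2,3-dihydro-4H-chromen-4-one (CNP0246822.1)
Conditions: TBAF (6 equiv), AcOH (6 equiv), THF, 0 °C to rt, under argon
Reagents that add atoms: none
Why: Fluoride cleavage of the three aryl silyl ethers and the primary alkyl silyl ether. Acetic acid buffers the fluoride, so the free 5-OH/4'-OH flavanone is not exposed to base and C2 should not be epimerized through the chalcone; the allylic alcohol and the catechol should tolerate these conditions.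

## Compound list

1 | 2-methyl-2-vinyloxirane (racemic) | CC1(C=C)CO1 | starting material
2 | 4-methyl-4-vinyl-1,3-dioxolan-2-one (racemic) | CC1(C=C)COC(=O)O1 | intermediate
3 | 1-(2,6-dihydroxy-4-methoxyphenyl)ethan-1-one | CC(=O)c1c(O)cc(OC)cc1O | starting material
4 | 1-{2,6-dihydroxy-3-[(2Z)-4-hydroxy-3-methylbut-2-en-1-yl]-4-methoxyphenyl}ethan-1-one | CC(=O)c1c(O)cc(OC)c(C/C=C(/C)CO)c1O | intermediate
5 | 1-{2-hydroxy-4-methoxy-3-[(2Z)-3-methyl-4-(triisopropylsilyloxy)but-2-en-1-yl]-6-(triisopropylsilyloxy)phenyl}ethan-1-one | CC(=O)c1c(O[Si](C(C)C)(C(C)C)C(C)C)cc(OC)c(C/C=C(/C)CO[Si](C(C)C)(C(C)C)C(C)C)c1O | intermediate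
6 | (2E)-3-(dimethylamino)-1-{2-hydroxy-4-methoxy-3-[(2Z)-3-methyl-4-(triisopropylsilyloxy)but-2-en-1-yl]-6-(triisopropylsilyloxy)phenyl}prop-2-en-1-one | CN(C)/C=C/C(=O)c1c(O[Si](C(C)C)(C(C)C)C(C)C)cc(OC)c(C/C=C(/C)CO[Si](C(C)C)(C(C)C)C(C)C)c1O | intermediate
7 | 7-methoxy-8-[(2Z)-3-methyl-4-(triisopropylsilyloxy)but-2-en-1-yl]-5-(triisopropylsilyloxy)-4H-chromen-4-one | COc1cc(O[Si](C(C)C)(C(C)C)C(C)C)c2c(c1C/C=C(/C)CO[Si](C(C)C)(C(C)C)C(C)C)OC=CC2=O | intermediate
8 | 4-bromobenzene-1,2-diol | Oc1ccc(Br)cc1O | starting material
9 | 4-bromo-1,2-bis(tert-butyldimethylsilyloxy)benzene | CC(C)(C)[Si](C)(C)Oc1ccc(Br)cc1O[Si](C)(C)C(C)(C)C | intermediate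
10 | [3,4-bis(tert-butyldimethylsilyloxy)phenyl]lithium | [Li]c1ccc(O[Si](C)(C)C(C)(C)C)c(O[Si](C)(C)C(C)(C)C)c1 | intermediate
11 | lithium [3,4-bis(tert-butyldimethylsilyloxy)phenyl]triisopropoxyborate | [Li+].CC(C)O[B-](OC(C)C)(OC(C)C)c1ccc(O[Si](C)(C)C(C)(C)C)c(O[Si](C)(C)C(C)(C)C)c1 | intermediate
12 | [3,4-bis(tert-butyldimethylsilyloxy)phenyl]boronic acid | OB(O)c1ccc(O[Si](C)(C)C(C)(C)C)c(O[Si](C)(C)C(C)(C)C)c1 | intermediate
13 | (2S)-2-[3,4-bis(tert-butyldimethylsilyloxy)phenyl]-7-methoxy-8-[(2Z)-3-methyl-4-(triisopropylsilyloxy)but-2-en-1-yl]-5-(triisopropylsilyloxy)-2,3-dihydro-4H-chromen-4-one | COc1cc(O[Si](C(C)C)(C(C)C)C(C)C)c2c(c1C/C=C(/C)CO[Si](C(C)C)(C(C)C)C(C)C)O[C@H](c1ccc(O[Si](C)(C)C(C)(C)C)c(O[Si](C)(C)C(C)(C)C)c1)CC2=O | intermediate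
14 | (2S)-2-(3,4-dihydroxyphenyl)-5-hydroxy-8-[(2Z)-4-hydroxy-3-methylbut-2-en-1-yl]-7-methoxy-2,3-dihydro-4H-chromen-4-one | COc1cc(O)c2c(c1C/C=C(/C)CO)O[C@H](c1ccc(O)c(O)c1)CC2=O | target

## Step count and least certain steps

Total step count: 8. Longest linear sequence: 6 steps (steps 1, 2, 3, 4, 7, 8); the boronic acid branch (steps 5, 6) joins at step 7.

**Step 2 (key step, proposed new method).**
- Most likely failure: loss of Z control. After the alkoxide is protonated by the phenol, only a hydrogen bond holds CH2OH anti, and the CH3/CH2OH pair on C3'' offers no steric bias, so syn/anti equilibration of the allyl could compete with C–C bond formation.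
- Further risks: O-allylation that does not revert, a second C-allylation, and palladium-mediated cyclization of the product's allylic alcohol onto the ortho phenol.
- Fallback by known chemistry, from 3 back to 5:
  - Propargyl alcohol is subjected to copper-catalysed anti-carbomagnesiation (MeMgBr, CuI cat.) and iodinolysis. This gives (Z)-3-iodo-2-methylprop-2-en-1-ol F1, whose geometry is fixed by the five-membered magnesium alkoxide chelate.
  - Silylation with TIPSCl gives the silyl ether F2.
  - Iodine–lithium exchange (t-BuLi, −78 °C) gives the configurationally stable vinyllithium F3, which is trapped with paraformaldehyde to give (2Z)-3-methyl-4-(triisopropylsilyloxy)but-2-en-1-ol F4.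
  - Appel bromination (CBr4, PPh3) gives the allylic bromide F5.
  - C-alkylation of the phenoxide of 3 with F5 (aq KOH, 0 °C to rt, the classical protocol for C-prenylation of phloroacetophenones; SN2, geometry retained, site fixed by symmetry) gives the mono-silylated ketone F6.
  - Silylation of O6 of F6 with TIPSCl returns to 5.

**Step 3.**
- Most likely failure: insufficient discrimination between the two chelated phenols, so that some silylation at O2 leads on to the 6-substituted series.
- Fallback, from 3 back to 5, which differentiates before the C–C bond is made: mono-silylation of 3, unambiguous because both hydroxyl groups are equivalent, gives 1-[2-hydroxy-4-methoxy-6-(triisopropylsilyloxy)phenyl]ethan-1-one F7.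
- F7 is allylated with 2 under the conditions of step 2 to give the ortho-allylated phenol F8. Attack now has to be steered to C3 by the ion pair and hydrogen bond with the free 2-OH and by the bulk of the silyloxy group next to C5. If step 2 is run by its own fallback, the sodium phenoxide of F7 is instead C-alkylated with the bromide of that fallback in toluene.
- Silylation of the primary alcohol of F8 gives 5.

**Step 7.**
- Most likely failures: slow addition to the electron-rich chromone, ring opening of the rhodium enolate by β-oxygen elimination, and incomplete or inverted facial selectivity of the diene ligand on this substituted chromone.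
- Fallback, from 7 and 12 back to 13: a racemic conjugate addition with an achiral divalent palladium catalyst (Pd(OCOCF3)2, 2,2'-bipyridine, aqueous medium, 60 to 80 °C), which can be run hot because no selectivity is at stake. It gives 13 together with its enantiomer F9.
- The mixture is resolved by Noyori-type asymmetric transfer hydrogenation (RhCl(Cp*)[(R,R)-TsDPEN], HCO2H/Et3N, EtOAc, rt), a kinetic resolution known for flavanones. The (R,R)-catalyst should deliver hydride to form a 4R carbinol, which is cis-compatible only with the 2R ketone. F9 is thus reduced to the cis-flavan-4-ol F10, and 13 is recovered and separated.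

**Step 8.**
- Most likely failures: ring opening and reclosure of ring C (epimerization at C2) if the fluoride is not fully buffered, and sluggish cleavage of the primary triisopropylsilyl ether under buffered conditions.
- Fallback, from 7 back to 14, which moves most of the deprotection in front of the stereocenter: chromone 7 is desilylated with TBAF to the achiral 5-hydroxychromone F11.
- The rhodium-catalysed addition of 12 is run on F11 without added base. Free hydroxyl groups are tolerated, and the hydrogen-bonded 5-OH activates the enone. This gives the flavanone F12, which carries only two aryl silyl ethers.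
- The aryl silyl ethers of F12 are cleaved with KHF2 in MeOH at rt, a mild method selective for phenolic silyl ethers, to give 14.

## Further compounds

F1 | step 2 | (2Z)-3-iodo-2-methylprop-2-en-1-ol | I/C=C(/C)CO
F2 | step 2 | {[(2Z)-3-iodo-2-methylprop-2-en-1-yl]oxy}triisopropylsilane | I/C=C(/C)CO[Si](C(C)C)(C(C)C)C(C)C
F3 | step 2 | [(1Z)-2-methyl-3-(triisopropylsilyloxy)prop-1-en-1-yl]lithium | [Li]/C=C(/C)CO[Si](C(C)C)(C(C)C)C(C)C
F4 | step 2 | (2Z)-3-methyl-4-(triisopropylsilyloxy)but-2-en-1-ol | OC/C=C(/C)CO[Si](C(C)C)(C(C)C)C(C)C
F5 | step 2 | {[(2Z)-4-bromo-2-methylbut-2-en-1-yl]oxy}triisopropylsilane | BrC/C=C(/C)CO[Si](C(C)C)(C(C)C)C(C)C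
F6 | step 2 | 1-{2,6-dihydroxy-4-methoxy-3-[(2Z)-3-methyl-4-(triisopropylsilyloxy)but-2-en-1-yl]phenyl}ethan-1-one | CC(=O)c1c(O)cc(OC)c(C/C=C(/C)CO[Si](C(C)C)(C(C)C)C(C)C)c1O
F7 | step 3 | 1-[2-hydroxy-4-methoxy-6-(triisopropylsilyloxy)phenyl]ethan-1-one | CC(=O)c1c(O)cc(OC)cc1O[Si](C(C)C)(C(C)C)C(C)C
F8 | step 3 | 1-{2-hydroxy-3-[(2Z)-4-hydroxy-3-methylbut-2-en-1-yl]-4-methoxy-6-(triisopropylsilyloxy)phenyl}ethan-1-one | CC(=O)c1c(O[Si](C(C)C)(C(C)C)C(C)C)cc(OC)c(C/C=C(/C)CO)c1O
F9 | step 7 | (2R)-2-[3,4-bis(tert-butyldimethylsilyloxy)phenyl]-7-methoxy-8-[(2Z)-3-methyl-4-(triisopropylsilyloxy)but-2-en-1-yl]-5-(triisopropylsilyloxy)-2,3-dihydro-4H-chromen-4-one | COc1cc(O[Si](C(C)C)(C(C)C)C(C)C)c2c(c1C/C=C(/C)CO[Si](C(C)C)(C(C)C)C(C)C)O[C@@H](c1ccc(O[Si](C)(C)C(C)(C)C)c(O[Si](C)(C)C(C)(C)C)c1)CC2=O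
F10 | step 7 | (2R,4R)-2-[3,4-bis(tert-butyldimethylsilyloxy)phenyl]-7-methoxy-8-[(2Z)-3-methyl-4-(triisopropylsilyloxy)but-2-en-1-yl]-5-(triisopropylsilyloxy)-3,4-dihydro-2H-chromen-4-ol | COc1cc(O[Si](C(C)C)(C(C)C)C(C)C)c2c(c1C/C=C(/C)CO[Si](C(C)C)(C(C)C)C(C)C)O[C@@H](c1ccc(O[Si](C)(C)C(C)(C)C)c(O[Si](C)(C)C(C)(C)C)c1)C[C@H]2O
F11 | step 8 | 5-hydroxy-8-[(2Z)-4-hydroxy-3-methylbut-2-en-1-yl]-7-methoxy-4H-chromen-4-one | COc1cc(O)c2c(c1C/C=C(/C)CO)OC=CC2=O
F12 | step 8 | (2S)-2-[3,4-bis(tert-butyldimethylsilyloxy)phenyl]-5-hydroxy-8-[(2Z)-4-hydroxy-3-methylbut-2-en-1-yl]-7-methoxy-2,3-dihydro-4H-chromen-4-one | COc1cc(O)c2c(c1C/C=C(/C)CO)O[C@H](c1ccc(O[Si](C)(C)C(C)(C)C)c(O[Si](C)(C)C(C)(C)C)c1)CC2=O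
A1 | alternative 1 | 1-[2,6-dihydroxy-4-methoxy-3-(3-methylbut-2-en-1-yl)phenyl]ethan-1-one | CC(=O)c1c(O)cc(OC)c(CC=C(C)C)c1O
A2 | alternative 1 | 1-{2,6-dihydroxy-3-[(2E)-4-hydroxy-3-methylbut-2-en-1-yl]-4-methoxyphenyl}ethan-1-one | CC(=O)c1c(O)cc(OC)c(C/C=C(\C)CO)c1O
A3 | alternative 1 | (2E)-1-{2,6-dihydroxy-3-[(2E)-4-hydroxy-3-methylbut-2-en-1-yl]-4-methoxyphenyl}-3-(3,4-dihydroxyphenyl)prop-2-en-1-one | COc1cc(O)c(C(=O)/C=C/c2ccc(O)c(O)c2)c(O)c1C/C=C(\C)CO
A4 | alternative 2 | (2S)-2-[3,4-bis(tert-butyldimethylsilyloxy)phenyl]-5-{[(2E)-4-(tert-butyldimethylsilyloxy)-3-methylbut-2-en-1-yl]oxy}-7-methoxy-2,3-dihydro-4H-chromen-4-one | COc1cc(OC/C=C(\C)CO[Si](C)(C)C(C)(C)C)c2c(c1)O[C@H](c1ccc(O[Si](C)(C)C(C)(C)C)c(O[Si](C)(C)C(C)(C)C)c1)CC2=O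
A5 | alternative 3 | 1-[2,6-dihydroxy-4-methoxy-3-(prop-2-en-1-yl)phenyl]ethan-1-one | C=CCc1c(OC)cc(O)c(C(C)=O)c1O
A6 | alternative 3 | 2-(3-acetyl-2,4-dihydroxy-6-methoxyphenyl)acetaldehyde | CC(=O)c1c(O)cc(OC)c(CC=O)c1O
A7 | alternative 3 | methyl (2Z)-4-(3-acetyl-2,4-dihydroxy-6-methoxyphenyl)-2-methylbut-2-enoate | COC(=O)/C(C)=C\Cc1c(OC)cc(O)c(C(C)=O)c1O
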